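4 questions stand here, and one share runs through them.

common to all: time 30 s
- dusk: E 2.0 mM; D 0.950 equiv; everything together at the start
- spring: E 2.0 mM; D 0.950 equiv (fed, over 25 s); all else is in the flask from the start; the feed brings no volume worth counting
- autumn: E 2.0 mM (fed, over 25 s); D 0.950 equiv; all else is in the flask from the start; the feed brings no volume worth counting

    E + D → E.D (k1 = 11.1 L mol⁻¹ s⁻¹)
    E + D → J (k2 = 119 L mol⁻¹ s⁻¹)
    E.D → X (k3 = 0.676 s⁻¹)

- which flask leads in amount of J, in percent of the E charged ("all alike" within 1.5 percentage points) (dusk / spring / autumn / all alike)
- how much J is there at the end, in percent of the E charged: dusk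
- how much J is there at the end, in percent of the E charged: spring
- how much J is there at the end, in percent of the E charged: autumn

Begin at the fork. E and D meet in both first steps, each going at constant times [E][D], so while they run, the step to J keeps a rate 10.7 times that of the step to E.D. Take the constant of the step to J over the sum of both constants, 91.5 %: this is the J share, the part of consumed E that ends as J, a selectivity reckoned from the two constants.

Now reckon the consumption. With partners in like amounts at the full charge, the mixture halves in 3.84 s, so dusk runs a clock of 7.81. Clock over one plus clock gives 88.6 % consumed, and the J share makes that 81.1 %. For a fed flask, count the charge as arriving at mid-feed, which leaves a clock of 4.55, and so 75.0 %. The rate [E][D] treats both partners alike, so this reckoning gives spring and autumn one number.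

The weak link is "like amounts", since D, the limiting reagent, stands at 0.950 equiv. Reforge it with the exact law for unequal partners, in which [E]/[D] starts at one over the equivalents and grows exponentially with the clock times the excess of E. This law reckons 86.0 % consumed for dusk and 79.5 % for a fed flask. I commit to 78.7 % for dusk, 72.7 % for spring and 72.7 % for autumn, which puts dusk in the lead.

The forecast names dusk, with 78.7 %, 68.9 % and 69.1 %, on the grounds that “the two fed flasks lose reaction time”, and it sets spring lower than I do by 3.8 percentage points.

The flask gives dusk first at 78.7 %, then autumn at 69.1 % and spring at 68.8 %. Spring holds 24.8 % of its E at 30.0 s, so 75.2 % is consumed, 4.2 points below my 79.5 %, and the J share turns that into 68.8 %. A neighbour of spring charged with 0.570 equiv of D ends with 49.7 % of its E, for which the J share gives 46.0 %, and that flask holds 46.0 % of J.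

(The constants used here stand for no real mixture; what happens was integrated by code.)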